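**Strategy.** Everything rests on cutting C5 out of the core. Without C5 the cycloheptene ring (C1, C6–C10; oxygen on C8, methyl on C10) is a benzene ring, so the hydroazulene is a 4-methoxy-2-methylphenyl group on C2 plus one carbenoid carbon on a ketone at C4. A rhodium carbenoid at C5 adds across the C1–C6 bond of that anisole (intramolecular Büchner reaction) and closes the cyclopentanone and the cycloheptatriene in one operation. The precursor is a C3-branched α-diazoketone made by Michael addition of an arylmalonate to an acrylimide and an auxiliary-controlled anti-aldol; a second, removable ester on C11′ blocks that acidic, insertion-prone position until the last step.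

Key step: step 16

**Remarks.**
- Atom labels: C1–C10 hydroazulene core, C11–C13 α-methylene lactone, C11′ (aryl-bearing), C12′ (carbonyl) and C13′ (CH2) of the arylacetic unit. α is the face of the core that carries the C2 oxygen, β the opposite face.
- Abbreviations: TBS = tert-butyldimethylsilyl; TBDPS = tert-butyldiphenylsilyl; E = CO2CH2CH2SiMe3; Ar = 4-[(TBDPS-oxy)methyl]-3-[(2R)-5-(TBS-oxy)pentan-2-yl]phenyl.
- Assumption: the aldol of step 12 follows the chelated Z-enolate model (aldehyde anti to the benzyl group), hence the R auxiliary.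
- Assumption: in lactones 29–42 either of the two equivalent E groups may have closed the ring, so C11′ is written without configuration; both forms converge in step 26.

**Route**

Step 1
Reactants: 1 pent-4-yn-1-ol
Product: 2 4-iodopent-4-en-1-ol
Conditions: NaI, Me3SiCl, H2O (0.5 equiv), MeCN, rt
Reagents that add atoms: sodium iodide, [Na+].[I-]
Why: Markovnikov hydroiodination of the terminal alkyne by HI made in the flask should give the 2-iodo-1-alkene that becomes the branched side chain.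

Step 2
Reactants: 2 4-iodopent-4-en-1-ol
Product: 3 tert-butyl[(4-iodopent-4-en-1-yl)oxy]dimethylsilane
Conditions: TBSCl, imidazole, CH2Cl2, 0 °C → rt
Reagents that add atoms: tert-butyldimethylsilyl chloride, CC(C)(C)[Si](C)(C)Cl
Why: Silylation of the primary alcohol gives the ether that is later exchanged for the side-chain acetate.

Step 3
Reactants: 3 tert-butyl[(4-iodopent-4-en-1-yl)oxy]dimethylsilane; 4 methyl 4-bromo-2-iodobenzoate
Product: 6 methyl 4-bromo-2-[5-(TBS-oxy)pent-1-en-2-yl]benzoate, via arylzinc iodide 5 (not isolated)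
Conditions: 4, Zn dust, LiCl, THF, 25 °C; then 3, Pd(PPh3)4 (3 mol%), THF, 50 °C
Reagents that add atoms: none
Why: LiCl-assisted zinc insertion into the ester-activated C–I bond followed by Negishi coupling should be selective because the alkenyl iodide adds to zerovalent palladium much faster than the aryl bromide.

Step 4
Reactants: 6 methyl 4-bromo-2-[5-(TBS-oxy)pent-1-en-2-yl]benzoate
Product: 7 4-bromo-2-[5-(TBS-oxy)pent-1-en-2-yl]benzoic acid
Conditions: LiOH, THF/MeOH/H2O, 40 °C; then 1 M HCl to pH 3, 0 °C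
Reagents that add atoms: lithium hydroxide, [Li+].[OH-]
Why: Saponification frees the carboxylic acid that directs the next step.

Step 5
Reactants: 7 4-bromo-2-[5-(TBS-oxy)pent-1-en-2-yl]benzoic acid
Product: 8 4-bromo-2-[(2R)-5-(TBS-oxy)pentan-2-yl]benzoic acid
Conditions: H2 (6 atm), [Ir(cod)(L)]B[3,5-(CF3)2C6H3]4 (1 mol%; L = spiro phosphine–oxazoline SIPHOX, enantiomer chosen for the R product), Et3N (0.5 equiv), MeOH, rt
Reagents that add atoms: none
Why: In this carboxy-directed iridium-catalysed asymmetric hydrogenation of a 1,1-disubstituted alkene the ortho carboxylate binds the metal and fixes the alkene face, which should set the benzylic R centre.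

Step 6
Reactants: 8 4-bromo-2-[(2R)-5-(TBS-oxy)pentan-2-yl]benzoic acid
Product: 9 {4-bromo-2-[(2R)-5-(TBS-oxy)pentan-2-yl]phenyl}methanol
Conditions: BH3·SMe2, THF, 0 °C → rt
Reagents that add atoms: none
Why: Borane reduces the carboxylic acid chemoselectively and leaves the aryl bromide and the silyl ether untouched.

Step 7
Reactants: 9 {4-bromo-2-[(2R)-5-(TBS-oxy)pentan-2-yl]phenyl}methanol
Product: 10 {4-bromo-2-[(2R)-5-(TBS-oxy)pentan-2-yl]benzyl}oxy(tert-butyl)diphenylsilane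
Conditions: TBDPSCl, imidazole, DMF, rt
Reagents that add atoms: tert-butyldiphenylsilyl chloride, CC(C)(C)[Si](Cl)(c1ccccc1)c1ccccc1
Why: The benzylic oxygen, free in the target, gets the TBDPS ether because it must outlast removal of the two TBS ethers (step 24) and fall to fluoride at the end (step 26).

Step 8
Reactants: 11 malonic acid
Product: 12 bis[2-(trimethylsilyl)ethyl] malonate
Conditions: Me3SiCH2CH2OH (2.1 equiv), N,N′-dicyclohexylcarbodiimide, DMAP (cat.), CH2Cl2, 0 °C → rt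
Reagents that add atoms: 2-(trimethylsilyl)ethanol, C[Si](C)(C)CCO
Why: Steglich esterification gives a malonate whose esters tolerate base, hydride and mild acid and are cleaved by fluoride.

Step 9
Reactants: 10 aryl bromide; 12 bis[2-(trimethylsilyl)ethyl] malonate
Product: 13 bis[2-(trimethylsilyl)ethyl] 2-Ar-malonate
Conditions: Pd(OAc)2 (2 mol%), P(t-Bu)3·HBF4 (4 mol%), K3PO4, toluene, 80 °C
Reagents that add atoms: none
Why: Palladium-catalysed α-arylation of a malonate with an unhindered aryl bromide stops at monoarylation because the product stays as its enolate.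

Step 10
Reactants: 14 (R)-4-benzyloxazolidin-2-one; 15 acryloyl chloride
Product: 16 (R)-3-acryloyl-4-benzyloxazolidin-2-one
Conditions: Et3N, LiCl, THF, −20 °C → rt
Reagents that add atoms: none
Why: Lithium-chloride-assisted N-acylation of the oxazolidinone gives the acrylimide without a strong base.

Step 11
Reactants: 13 bis[2-(trimethylsilyl)ethyl] 2-Ar-malonate; 16 (R)-3-acryloyl-4-benzyloxazolidin-2-one
Product: 17 bis[2-(trimethylsilyl)ethyl] 2-Ar-2-{3-[(4R)-4-benzyl-2-oxooxazolidin-3-yl]-3-oxopropyl}malonate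
Conditions: DBU (0.2 equiv), MeCN, 0 °C → rt
Reagents that add atoms: none
Why: Base-catalysed Michael addition of the arylmalonate forms the C11′–C13′ bond and makes C11′ quaternary, so no stereocentre, acidic hydrogen or insertable C–H bond exists there.

Step 12
Reactants: 17 Michael adduct; 18 4-methoxy-2-methylbenzaldehyde
Product: 20 anti-aldol adduct (imide of 17 with C3 S bearing the C2 R carbinol HO–CH(4-methoxy-2-methylphenyl)), via trimethylsilyl ether 19 (not isolated)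
Conditions: MgCl2 (0.2 equiv), Et3N, Me3SiCl, EtOAc, 23 °C; then PPTS, MeOH, 0 °C
Reagents that add atoms: none
Why: In this magnesium-halide-catalysed direct anti-aldol of an N-acyloxazolidinone the chelated Z-enolate is attacked anti to the benzyl group (C3 S) through a boat transition state (anti, C2 R), and silylation of the aldolate turns the catalyst over.

Step 13
Reactants: 20 anti-aldol adduct
Product: 21 C2 TBS ether of 20
Conditions: TBSOTf, 2,6-lutidine, CH2Cl2, −78 → 0 °C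
Reagents that add atoms: tert-butyldimethylsilyl triflate, CC(C)(C)[Si](C)(C)OS(=O)(=O)C(F)(F)F
Why: Silylation of the benzylic alcohol prevents retro-aldol and gives the bulky C2 group that later directs protonation at C10.

Step 14
Reactants: 21 silylated imide
Product: 22 (2S)-2-[(R)-(TBS-oxy)(4-methoxy-2-methylphenyl)methyl]-4-Ar-4,4-di-E-butanoic acid
Conditions: LiOH, H2O2, THF/H2O, 0 °C; then Na2SO3; 1 M HCl to pH 3
Reagents that add atoms: hydrogen peroxide, OO
Why: Hydroperoxide attacks the exocyclic imide carbonyl selectively, so the auxiliary is removed without epimerising C3 or touching the hindered malonate esters.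

Step 15
Reactants: 22 carboxylic acid
Product: 24 α-diazoketone (C4 ketone, C5 diazo carbon; C3 S, C2 R), via mixed carbonic anhydride 23 (not isolated)
Conditions: i-BuOCOCl, Et3N, THF, −20 °C; then CH2N2, Et2O, 0 °C → rt
Reagents that add atoms: diazomethane, C=[N+]=[N-]
Why: Acylation of diazomethane by the mixed anhydride (first stage of the Arndt–Eistert sequence) gives the diazoketone without acid, so the silyl ethers survive.

Step 16
Reactants: 24 α-diazoketone
Product: 26 methoxy azulenone (cycloheptatriene: C4 ketone, C5–H, C6=C7, C8(OMe)=C9, C10(Me)=C1; 2α-OTBS; 3α-CH2C(Ar)E2), via norcaradiene 25 (not isolated)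
Conditions: Rh2(OAc)4 (1 mol%), CH2Cl2, 40 °C, slow addition of 24 (final 5 mM); filtration through basic alumina
Reagents that add atoms: none
Why: Rh2(OAc)4 turns the diazo carbon C5 into an electrophilic carbenoid that cyclopropanates the C1–C6 (ipso–ortho) bond of the anisole to norcaradiene 25, which opens by 6π disrotatory electrocyclisation to cycloheptatriene 26. The closest known reaction is the intramolecular Büchner reaction of 1-diazo-4-arylbutan-2-ones to 8aH-azulenones under dirhodium tetracarboxylate catalysis. The cyclopentanone closes by attack of the tethered carbenoid on the arene (C5–C1 bond through the tether C5–C4–C3–C2–C1), and the seven-membered ring arises by ring expansion of the benzene when the C1–C6 cyclopropane bond breaks after C5–C6 has formed. The one new stereocentre, C5, follows from the cis-fused cyclopropane on the arene face set by the C2/C3 substituents and is erased in step 17. The step needs chemoselective addition at the free ortho carbon: the methoxy group para to C1 makes this ring the most nucleophilic π system, the methyl group blocks the other ortho carbon, the second arene is reachable only through a six-membered closure, and the quaternary C11′ removes the only C–H bond open to 1,5-insertion. The methoxy group survives as the C8 enol ether and the aryl methyl becomes the C10 methyl.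

Step 17
Reactants: 26 methoxy azulenone
Product: 27 conjugated enone (C4 ketone, C1=C5, C6=C7, C8(OMe)=C9; 10α-methyl, 10β-H)
Conditions: Et3N (0.5 equiv), CH2Cl2, 0 °C → rt, stopped at full conversion
Reagents that add atoms: none
Why: In this base-mediated isomerisation of an 8aH-azulenone to the 3,4-dihydroazulen-1(2H)-one, Et3N removes the doubly allylic C5–H next to the ketone and the extended enolate should be reprotonated at C10 on the β face, anti to the C2 silyl ether, which leaves the methyl α; mild base and short contact keep the product from re-enolising.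

Step 18
Reactants: 27 conjugated enone
Product: 29 δ-lactone dienol ether (4β-methyl; C4–O–C12′ lactone cis-fused at C3–C4; C11′ bears Ar and E), via dichlorocerium alkoxide 28 (not isolated)
Conditions: MeLi, CeCl3, THF, −78 °C; then 0 °C → rt; aq. NH4Cl
Reagents that add atoms: methyllithium, [Li]C
Why: Organocerium 1,2-addition to the enolisable cyclopentenone should occur anti to the C3 side chain and the C2 silyl ether (methyl β, alkoxide α), and the alkoxide, cis to C13′, then closes the δ-lactone on one of the two equivalent ester groups by transesterification.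

Step 19
Reactants: 29 δ-lactone dienol ether
Product: 30 dienone lactone (C8 ketone, C6=C7, C1=C5)
Conditions: (CO2H)2, THF/H2O, 0 °C → rt
Reagents that add atoms: water, O
Why: In this enol ether hydrolysis protonation at C9 gives the oxocarbenium ion at C8 and, after loss of methanol, the ketone conjugated with C6=C7 and C1=C5; oxalic acid is mild enough for the allylic lactone and the silyl ethers.

Step 20
Reactants: 30 dienone lactone
Product: 32 keto ester (C8 ketone, 7α-CH2CO2t-Bu, C6 H2), via lithium enolate 31 (not isolated)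
Conditions: LiBH(s-Bu)3 (1.05 equiv), THF, −78 °C; then BrCH2CO2t-Bu, DMPU, −78 → −20 °C; then DBU (0.2 equiv), CH2Cl2, rt
Reagents that add atoms: tert-butyl bromoacetate, CC(C)(C)OC(=O)CBr
Why: In this reductive alkylation of an enone, hydride adds 1,4 at the unhindered C6 (C1 is fully substituted) to give the C7=C8 enolate regiospecifically, the bromoacetate alkylates C7, and DBU lets the epimerisable side chain settle equatorial, cis to the C10 methyl, which allylic strain with the C2 substituent holds pseudo-axial.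

Step 21
Reactants: 32 keto ester
Product: 33 8α-hydroxy tert-butyl ester (OH cis to the C7 side chain)
Conditions: LiBH(s-Bu)3, THF, −78 °C; then AcOH
Reagents that add atoms: none
Why: The bulky hydride should attack the C8 ketone from the β face, opposite the pseudo-axial C10 methyl, giving the axial α-alcohol, and the tert-butyl ester does not lactonise.

Step 22
Reactants: 33 8α-hydroxy tert-butyl ester
Product: 35 trans-fused γ-lactone (8β-O, 7α-C11; C11 H2), via C8 triflate 34 (not isolated)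
Conditions: Tf2O, pyridine, CH2Cl2, −78 → 0 °C
Reagents that add atoms: none
Why: The carbonyl oxygen of the tert-butyl ester displaces the triflate from the back (5-exo-tet neighbouring-group participation) and the dialkoxycarbenium ion loses isobutene, so the lactone forms with inversion at C8 and is trans-fused.

Step 23
Reactants: 35 trans-fused γ-lactone
Product: 39 α-methylene γ-lactone, via lactone lithium enolate 36 (not isolated), via Mannich base 37 (not isolated), via trimethylammonium iodide 38 (not isolated)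
Conditions: LiN(i-Pr)2, THF, −78 °C; CH2=NMe2+ I−, −78 → 0 °C; then MeI, MeOH/CH2Cl2, rt; then aq. NaHCO3, CH2Cl2
Reagents that add atoms: dimethyl(methylidene)ammonium iodide, C=[N+](C)C.[I-]
Why: Only the γ-lactone has α-hydrogens because C11′ is quaternary, so its enolate is aminomethylated (Mannich) and quaternisation then E1cB loss of trimethylamine gives the C11=C13 alkene (Eschenmoser methylenation).

Step 24
Reactants: 39 α-methylene γ-lactone
Product: 40 diol (C2–OH and side-chain primary OH free; TBDPS and E retained)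
Conditions: HF·pyridine, pyridine, THF, 0 °C → rt, monitored
Reagents that add atoms: none
Why: Buffered HF·pyridine should cleave the two TBS ethers faster than the primary TBDPS ether and does not fragment the 2-(trimethylsilyl)ethyl ester.

Step 25
Reactants: 40 diol
Product: 41 diacetate
Conditions: Ac2O, pyridine, DMAP (cat.), CH2Cl2, 0 °C
Reagents that add atoms: acetic anhydride, CC(=O)OC(C)=O
Why: DMAP-catalysed acetylation caps the C2 and side-chain alcohols at once and removes the free C2 hydroxyl before it can attack the δ-lactone.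

Step 26
Reactants: 41 diacetate
Product: 43 CNP0205574.1, via malonic half-acid 42 (not isolated)
Conditions: Bu4NF, AcOH (1:1), THF, 0 → 40 °C
Reagents that add atoms: none
Why: Fluoride removes the TBDPS ether and fragments the 2-(trimethylsilyl)ethyl ester, and the α-aryl malonic half-acid loses CO2 to an enol that should be protonated on the convex face (syn to H3 and the C4 methyl), placing the aryl group equatorial, which is also the expected thermodynamic configuration at C11′.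

**Compound list**

1 | pent-4-yn-1-ol | C#CCCCO | starting material
2 | 4-iodopent-4-en-1-ol | C=C(I)CCCO | intermediate
3 | tert-butyl[(4-iodopent-4-en-1-yl)oxy]dimethylsilane | C=C(I)CCCO[Si](C)(C)C(C)(C)C | intermediate
4 | methyl 4-bromo-2-iodobenzoate | COC(=O)c1ccc(Br)cc1I | starting material
5 | [5-bromo-2-(methoxycarbonyl)phenyl]zinc iodide | COC(=O)c1ccc(Br)cc1[Zn]I | intermediate
6 | methyl 4-bromo-2-[5-(TBS-oxy)pent-1-en-2-yl]benzoate | COC(=O)c1ccc(Br)cc1C(=C)CCCO[Si](C)(C)C(C)(C)C | intermediate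
7 | 4-bromo-2-[5-(TBS-oxy)pent-1-en-2-yl]benzoic acid | OC(=O)c1ccc(Br)cc1C(=C)CCCO[Si](C)(C)C(C)(C)C | intermediate
8 | 4-bromo-2-[(2R)-5-(TBS-oxy)pentan-2-yl]benzoic acid | OC(=O)c1ccc(Br)cc1[C@H](C)CCCO[Si](C)(C)C(C)(C)C | intermediate
9 | {4-bromo-2-[(2R)-5-(TBS-oxy)pentan-2-yl]phenyl}methanol | OCc1ccc(Br)cc1[C@H](C)CCCO[Si](C)(C)C(C)(C)C | intermediate
10 | TBDPS ether of 9 (aryl bromide) | CC(C)(C)[Si](OCc1ccc(Br)cc1[C@H](C)CCCO[Si](C)(C)C(C)(C)C)(c1ccccc1)c1ccccc1 | intermediate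
11 | malonic acid | OC(=O)CC(=O)O | starting material
12 | bis[2-(trimethylsilyl)ethyl] malonate | C[Si](C)(C)CCOC(=O)CC(=O)OCC[Si](C)(C)C | intermediate
13 | bis[2-(trimethylsilyl)ethyl] 2-Ar-malonate | C[Si](C)(C)CCOC(=O)C(C(=O)OCC[Si](C)(C)C)c1ccc(CO[Si](c2ccccc2)(c2ccccc2)C(C)(C)C)c([C@H](C)CCCO[Si](C)(C)C(C)(C)C)c1 | intermediate
14 | (R)-4-benzyloxazolidin-2-one | O=C1OC[C@@H](Cc2ccccc2)N1 | starting material
15 | acryloyl chloride | C=CC(Cl)=O | starting material
16 | (R)-3-acryloyl-4-benzyloxazolidin-2-one | O=C1OC[C@@H](Cc2ccccc2)N1C(=O)C=C | intermediate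
17 | Michael adduct: 2-Ar-2-{3-[(4R)-4-benzyl-2-oxooxazolidin-3-yl]-3-oxopropyl}malonate, bis-E ester | O=C1OC[C@@H](Cc2ccccc2)N1C(=O)CCC(C(=O)OCC[Si](C)(C)C)(C(=O)OCC[Si](C)(C)C)c1ccc(CO[Si](c2ccccc2)(c2ccccc2)C(C)(C)C)c([C@H](C)CCCO[Si](C)(C)C(C)(C)C)c1 | intermediate
18 | 4-methoxy-2-methylbenzaldehyde | COc1ccc(C=O)c(C)c1 | starting material
19 | trimethylsilyl ether of aldol adduct 20 | O=C1OC[C@@H](Cc2ccccc2)N1C(=O)[C@@H](CC(C(=O)OCC[Si](C)(C)C)(C(=O)OCC[Si](C)(C)C)c1ccc(CO[Si](c2ccccc2)(c2ccccc2)C(C)(C)C)c([C@H](C)CCCO[Si](C)(C)C(C)(C)C)c1)[C@@H](O[Si](C)(C)C)c1ccc(OC)cc1C | intermediate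
20 | anti-aldol adduct (C3 S, C2 R; free C2–OH) | O=C1OC[C@@H](Cc2ccccc2)N1C(=O)[C@@H](CC(C(=O)OCC[Si](C)(C)C)(C(=O)OCC[Si](C)(C)C)c1ccc(CO[Si](c2ccccc2)(c2ccccc2)C(C)(C)C)c([C@H](C)CCCO[Si](C)(C)C(C)(C)C)c1)[C@@H](O)c1ccc(OC)cc1C | intermediate
21 | C2 TBS ether of 20 | O=C1OC[C@@H](Cc2ccccc2)N1C(=O)[C@@H](CC(C(=O)OCC[Si](C)(C)C)(C(=O)OCC[Si](C)(C)C)c1ccc(CO[Si](c2ccccc2)(c2ccccc2)C(C)(C)C)c([C@H](C)CCCO[Si](C)(C)C(C)(C)C)c1)[C@@H](O[Si](C)(C)C(C)(C)C)c1ccc(OC)cc1C | intermediate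
22 | (2S)-2-[(R)-(TBS-oxy)(4-methoxy-2-methylphenyl)methyl]-4-Ar-4,4-di-E-butanoic acid | OC(=O)[C@@H](CC(C(=O)OCC[Si](C)(C)C)(C(=O)OCC[Si](C)(C)C)c1ccc(CO[Si](c2ccccc2)(c2ccccc2)C(C)(C)C)c([C@H](C)CCCO[Si](C)(C)C(C)(C)C)c1)[C@@H](O[Si](C)(C)C(C)(C)C)c1ccc(OC)cc1C | intermediate
23 | isobutyl carbonic mixed anhydride of 22 | CC(C)COC(=O)OC(=O)[C@@H](CC(C(=O)OCC[Si](C)(C)C)(C(=O)OCC[Si](C)(C)C)c1ccc(CO[Si](c2ccccc2)(c2ccccc2)C(C)(C)C)c([C@H](C)CCCO[Si](C)(C)C(C)(C)C)c1)[C@@H](O[Si](C)(C)C(C)(C)C)c1ccc(OC)cc1C | intermediate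
24 | α-diazoketone (key-step precursor; C3 S, C2 R) | [N-]=[N+]=CC(=O)[C@@H](CC(C(=O)OCC[Si](C)(C)C)(C(=O)OCC[Si](C)(C)C)c1ccc(CO[Si](c2ccccc2)(c2ccccc2)C(C)(C)C)c([C@H](C)CCCO[Si](C)(C)C(C)(C)C)c1)[C@@H](O[Si](C)(C)C(C)(C)C)c1ccc(OC)cc1C | intermediate
25 | norcaradiene (cyclopropane C5–C1–C6; diene C7=C8(OMe), C9=C10(Me)) | O=C1[C@@H](CC(C(=O)OCC[Si](C)(C)C)(C(=O)OCC[Si](C)(C)C)c4ccc(CO[Si](c5ccccc5)(c5ccccc5)C(C)(C)C)c([C@H](C)CCCO[Si](C)(C)C(C)(C)C)c4)[C@@H](O[Si](C)(C)C(C)(C)C)[C@@]23C(C)=CC(OC)=C[C@@H]2[C@@H]13 | intermediate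
26 | methoxy azulenone (cycloheptatriene; C5 epimer drawn is transient) | O=C1[C@@H](CC(C(=O)OCC[Si](C)(C)C)(C(=O)OCC[Si](C)(C)C)c3ccc(CO[Si](c4ccccc4)(c4ccccc4)C(C)(C)C)c([C@H](C)CCCO[Si](C)(C)C(C)(C)C)c3)[C@@H](O[Si](C)(C)C(C)(C)C)C2=C(C)C=C(OC)C=C[C@@H]12 | intermediate
27 | conjugated enone (C1=C5; 10α-methyl) | O=C1[C@@H](CC(C(=O)OCC[Si](C)(C)C)(C(=O)OCC[Si](C)(C)C)c3ccc(CO[Si](c4ccccc4)(c4ccccc4)C(C)(C)C)c([C@H](C)CCCO[Si](C)(C)C(C)(C)C)c3)[C@@H](O[Si](C)(C)C(C)(C)C)C2=C1C=CC(OC)=C[C@@H]2C | intermediate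
28 | dichlorocerium C4 alkoxide (4β-methyl) | COC1=C[C@H](C)C2=C(C=C1)[C@@](C)(O[Ce](Cl)Cl)[C@@H](CC(C(=O)OCC[Si](C)(C)C)(C(=O)OCC[Si](C)(C)C)c3ccc(CO[Si](c4ccccc4)(c4ccccc4)C(C)(C)C)c([C@H](C)CCCO[Si](C)(C)C(C)(C)C)c3)[C@H]2O[Si](C)(C)C(C)(C)C | intermediate
29 | δ-lactone dienol ether | COC1=C[C@H](C)C2=C(C=C1)[C@@]1(C)OC(=O)C(C(=O)OCC[Si](C)(C)C)(c3ccc(CO[Si](c4ccccc4)(c4ccccc4)C(C)(C)C)c([C@H](C)CCCO[Si](C)(C)C(C)(C)C)c3)C[C@H]1[C@H]2O[Si](C)(C)C(C)(C)C | intermediate
30 | dienone lactone (C8 ketone, C6=C7, C1=C5) | O=C1C[C@H](C)C2=C(C=C1)[C@@]1(C)OC(=O)C(C(=O)OCC[Si](C)(C)C)(c3ccc(CO[Si](c4ccccc4)(c4ccccc4)C(C)(C)C)c([C@H](C)CCCO[Si](C)(C)C(C)(C)C)c3)C[C@H]1[C@H]2O[Si](C)(C)C(C)(C)C | intermediate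
31 | lithium C7=C8 enolate | [Li]OC=1C[C@H](C)C2=C(CC=1)[C@@]1(C)OC(=O)C(C(=O)OCC[Si](C)(C)C)(c3ccc(CO[Si](c4ccccc4)(c4ccccc4)C(C)(C)C)c([C@H](C)CCCO[Si](C)(C)C(C)(C)C)c3)C[C@H]1[C@H]2O[Si](C)(C)C(C)(C)C | intermediate
32 | keto ester (7α-CH2CO2t-Bu) | O=C1C[C@H](C)C2=C(C[C@@H]1CC(=O)OC(C)(C)C)[C@@]1(C)OC(=O)C(C(=O)OCC[Si](C)(C)C)(c3ccc(CO[Si](c4ccccc4)(c4ccccc4)C(C)(C)C)c([C@H](C)CCCO[Si](C)(C)C(C)(C)C)c3)C[C@H]1[C@H]2O[Si](C)(C)C(C)(C)C | intermediate
33 | 8α-hydroxy tert-butyl ester | O[C@@H]1C[C@H](C)C2=C(C[C@@H]1CC(=O)OC(C)(C)C)[C@@]1(C)OC(=O)C(C(=O)OCC[Si](C)(C)C)(c3ccc(CO[Si](c4ccccc4)(c4ccccc4)C(C)(C)C)c([C@H](C)CCCO[Si](C)(C)C(C)(C)C)c3)C[C@H]1[C@H]2O[Si](C)(C)C(C)(C)C | intermediate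
34 | 8α-triflate | FC(F)(F)S(=O)(=O)O[C@@H]1C[C@H](C)C2=C(C[C@@H]1CC(=O)OC(C)(C)C)[C@@]1(C)OC(=O)C(C(=O)OCC[Si](C)(C)C)(c3ccc(CO[Si](c4ccccc4)(c4ccccc4)C(C)(C)C)c([C@H](C)CCCO[Si](C)(C)C(C)(C)C)c3)C[C@H]1[C@H]2O[Si](C)(C)C(C)(C)C | intermediate
35 | trans-fused γ-lactone (8β-O, 7α-C11) | O=C1O[C@H]2C[C@H](C)C3=C(C[C@@H]2C1)[C@@]1(C)OC(=O)C(C(=O)OCC[Si](C)(C)C)(c4ccc(CO[Si](c5ccccc5)(c5ccccc5)C(C)(C)C)c([C@H](C)CCCO[Si](C)(C)C(C)(C)C)c4)C[C@H]1[C@H]3O[Si](C)(C)C(C)(C)C | intermediate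
36 | lithium enolate of γ-lactone 35 | [Li]OC=1O[C@H]2C[C@H](C)C3=C(C[C@@H]2C=1)[C@@]1(C)OC(=O)C(C(=O)OCC[Si](C)(C)C)(c4ccc(CO[Si](c5ccccc5)(c5ccccc5)C(C)(C)C)c([C@H](C)CCCO[Si](C)(C)C(C)(C)C)c4)C[C@H]1[C@H]3O[Si](C)(C)C(C)(C)C | intermediate
37 | C11 Mannich base (CH2NMe2; C11 unassigned) | CN(C)CC1C(=O)O[C@H]2C[C@H](C)C3=C(C[C@H]12)[C@@]1(C)OC(=O)C(C(=O)OCC[Si](C)(C)C)(c4ccc(CO[Si](c5ccccc5)(c5ccccc5)C(C)(C)C)c([C@H](C)CCCO[Si](C)(C)C(C)(C)C)c4)C[C@H]1[C@H]3O[Si](C)(C)C(C)(C)C | intermediate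
38 | C11 trimethylammoniomethyl iodide | C[N+](C)(C)CC1C(=O)O[C@H]2C[C@H](C)C3=C(C[C@H]12)[C@@]1(C)OC(=O)C(C(=O)OCC[Si](C)(C)C)(c4ccc(CO[Si](c5ccccc5)(c5ccccc5)C(C)(C)C)c([C@H](C)CCCO[Si](C)(C)C(C)(C)C)c4)C[C@H]1[C@H]3O[Si](C)(C)C(C)(C)C.[I-] | intermediate
39 | α-methylene γ-lactone (silyl groups and E in place) | C=C1C(=O)O[C@H]2C[C@H](C)C3=C(C[C@H]12)[C@@]1(C)OC(=O)C(C(=O)OCC[Si](C)(C)C)(c4ccc(CO[Si](c5ccccc5)(c5ccccc5)C(C)(C)C)c([C@H](C)CCCO[Si](C)(C)C(C)(C)C)c4)C[C@H]1[C@H]3O[Si](C)(C)C(C)(C)C | intermediate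
40 | diol (C2–OH, side-chain OH) | C=C1C(=O)O[C@H]2C[C@H](C)C3=C(C[C@H]12)[C@@]1(C)OC(=O)C(C(=O)OCC[Si](C)(C)C)(c4ccc(CO[Si](c5ccccc5)(c5ccccc5)C(C)(C)C)c([C@H](C)CCCO)c4)C[C@H]1[C@H]3O | intermediate
41 | diacetate | C=C1C(=O)O[C@H]2C[C@H](C)C3=C(C[C@H]12)[C@@]1(C)OC(=O)C(C(=O)OCC[Si](C)(C)C)(c4ccc(CO[Si](c5ccccc5)(c5ccccc5)C(C)(C)C)c([C@H](C)CCCOC(C)=O)c4)C[C@H]1[C@H]3OC(C)=O | intermediate
42 | malonic half-acid (C11′ CO2H, benzylic OH free) | C=C1C(=O)O[C@H]2C[C@H](C)C3=C(C[C@H]12)[C@@]1(C)OC(=O)C(C(=O)O)(c4ccc(CO)c([C@H](C)CCCOC(C)=O)c4)C[C@H]1[C@H]3OC(C)=O | intermediate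
43 | CNP0205574.1 | C=C1C(=O)O[C@H]2C[C@H](C)C3=C(C[C@H]12)[C@@]1(C)OC(=O)[C@@H](c2ccc(CO)c([C@H](C)CCCOC(C)=O)c2)C[C@H]1[C@H]3OC(C)=O | target

**Step count.** Total: 26 steps. Longest linear sequence: 24 steps (steps 1–7, 9, 11–26).

**Steps most likely to fail**

Step 16 (Büchner reaction). The carbenoid may be lost to dimerisation or to capture by the C2 silyl ether oxygen, and the cycloheptatriene may collapse under trace acid to a 2-tetralone through its norcaradiene form. The fallback sets out from acid 22 and uses a doubly stabilised diazo compound. Activation of 22 with 1,1′-carbonyldiimidazole and reaction with Mg(O2CCH2CO2CH2CH=CH2)2 gives the allyl β-keto ester F1. Diazo transfer (4-acetamidobenzenesulfonyl azide, Et3N, MeCN) gives the 2-diazo-3-oxo ester F2. Rh2(O2CC3F7)4 in CH2Cl2 forms the same C5–C1 and C5–C6 bonds and gives the C5-allyloxycarbonyl cycloheptatriene F3, which has no C5–H. Pd(PPh3)4 and morpholine in THF remove the allyl group; the β-keto acid loses CO2 and the dienol is protonated at C10 anti to the C2 silyl ether. The fallback returns to the route at enone 27.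

Step 17 (isomerisation). The extended enolate may be reprotonated at C7 or C9 (exocyclic or push–pull isomers), or at C10 from the α face. The fallback sets out from 26 and postpones the alkene shift until a conjugated dienone is the thermodynamic sink. MeLi/CeCl3 adds to the C4 ketone of 26 and the alkoxide lactonises, giving the cycloheptatriene lactone F4, which can no longer enolise at C5. Oxalic acid in THF/H2O hydrolyses the enol ether to the C8 ketone F5 (C6=C7 enone, C10=C1 alkene, C5–H). DBU in CH2Cl2 removes C5–H (γ to the C8 enone) and reprotonates at C10, again anti to the silyl ether, to give the linear dienone. The fallback returns at dienone lactone 30.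

Step 20 (reductive alkylation). Hydride may add at C8 (1,2) or C1 (1,6), or proton exchange may scramble the enolate before alkylation (C9 alkylation, dialkylation). The fallback sets out from 30 and forms the C7–C11 bond by cross-coupling. α-Iodination (I2, pyridine, CH2Cl2) gives the 7-iodo dienone F6. Negishi coupling with the Reformatsky reagent BrZnCH2CO2t-Bu (Pd(PPh3)4, THF, 50 °C) gives the 7-substituted dienone F7. Conjugate reduction with [(Ph3P)CuH]6 in benzene, aqueous work-up and equilibration with DBU saturate C6=C7. The fallback returns at keto ester 32.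

**Further compounds**

F1 | step 16 | allyl β-keto ester from 22 (C4 ketone, C5 H2, CO2-allyl) | C=CCOC(=O)CC(=O)[C@@H](CC(C(=O)OCC[Si](C)(C)C)(C(=O)OCC[Si](C)(C)C)c1ccc(CO[Si](c2ccccc2)(c2ccccc2)C(C)(C)C)c([C@H](C)CCCO[Si](C)(C)C(C)(C)C)c1)[C@@H](O[Si](C)(C)C(C)(C)C)c1ccc(OC)cc1C
F2 | step 16 | allyl 2-diazo-3-oxo ester | C=CCOC(=O)C(=[N+]=[N-])C(=O)[C@@H](CC(C(=O)OCC[Si](C)(C)C)(C(=O)OCC[Si](C)(C)C)c1ccc(CO[Si](c2ccccc2)(c2ccccc2)C(C)(C)C)c([C@H](C)CCCO[Si](C)(C)C(C)(C)C)c1)[C@@H](O[Si](C)(C)C(C)(C)C)c1ccc(OC)cc1C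
F3 | step 16 | C5-allyloxycarbonyl methoxy azulenone (C5 unassigned) | O=C1[C@@H](CC(C(=O)OCC[Si](C)(C)C)(C(=O)OCC[Si](C)(C)C)c3ccc(CO[Si](c4ccccc4)(c4ccccc4)C(C)(C)C)c([C@H](C)CCCO[Si](C)(C)C(C)(C)C)c3)[C@@H](O[Si](C)(C)C(C)(C)C)C2=C(C)C=C(OC)C=CC12C(=O)OCC=C
F4 | step 17 | cycloheptatriene δ-lactone (C5–H, C6=C7, C8(OMe)=C9, C10(Me)=C1) | COC1=CC(C)=C2[C@@H](C=C1)[C@@]1(C)OC(=O)C(C(=O)OCC[Si](C)(C)C)(c3ccc(CO[Si](c4ccccc4)(c4ccccc4)C(C)(C)C)c([C@H](C)CCCO[Si](C)(C)C(C)(C)C)c3)C[C@H]1[C@H]2O[Si](C)(C)C(C)(C)C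
F5 | step 17 | deconjugated C8 ketone (C6=C7, C10(Me)=C1, C5–H) | O=C1CC(C)=C2[C@@H](C=C1)[C@@]1(C)OC(=O)C(C(=O)OCC[Si](C)(C)C)(c3ccc(CO[Si](c4ccccc4)(c4ccccc4)C(C)(C)C)c([C@H](C)CCCO[Si](C)(C)C(C)(C)C)c3)C[C@H]1[C@H]2O[Si](C)(C)C(C)(C)C
F6 | step 20 | 7-iodo dienone lactone | O=C1C[C@H](C)C2=C(C=C1I)[C@@]1(C)OC(=O)C(C(=O)OCC[Si](C)(C)C)(c3ccc(CO[Si](c4ccccc4)(c4ccccc4)C(C)(C)C)c([C@H](C)CCCO[Si](C)(C)C(C)(C)C)c3)C[C@H]1[C@H]2O[Si](C)(C)C(C)(C)C
F7 | step 20 | 7-(tert-butoxycarbonylmethyl) dienone lactone | O=C1C[C@H](C)C2=C(C=C1CC(=O)OC(C)(C)C)[C@@]1(C)OC(=O)C(C(=O)OCC[Si](C)(C)C)(c3ccc(CO[Si](c4ccccc4)(c4ccccc4)C(C)(C)C)c([C@H](C)CCCO[Si](C)(C)C(C)(C)C)c3)C[C@H]1[C@H]2O[Si](C)(C)C(C)(C)C
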